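All runs stem from a simulated flask for substances that don't exist, and the scatter is random.

| flask | G | remark | time |
|---|---|---|---|
| delta | 2 M | the very flask that is asked about, followed so far |  |
| flask | 2.0 M |  | 15 d |

delta run (percent of the G charged)

| time / d | E / % |
|---|---|
| 0.167 | 26.8 |
| 0.500 | 37.2 |
| 0.833 | 39.8 |
| 1.25 | 40.2 |
| 1.67 | 39.9 |
| 2.50 | 39.6 |
| 3.00 | 40.2 |

(standard deviation of a reading: 0.3 percentage points)

- the reaction counts as stopped when no species that holds the G changes by six tenths of a point or more over the second half of the time

1. which holds at 15 d: what has brought the reaction to rest, or that it has not come to rest (it is still moving / all of G has reacted / forward and back rates have come level)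
2. E at 15 d, in percent of the G charged

I started from the leftover: E read 40.2% at 3.00 d, so 59.8% of the G charged to this flask stood in nothing I could read. I wanted two times. At 0.167 d the reading was 26.8%, so the gap to the level had shrunk by a factor of 3.00. Taken as first order, that gave 0.105 d for the approach half-life, the time in which the gap between E and its level halves. The other time was the asked 15 d, far longer than that, at 143 half-lives. So I expected E to stay at its level, but the count could not say what had stopped it.

The forecast gave forward and back rates have come level and 40%, reasoning that “a stop at 40% with 60% of the G unaccounted for points to a reversible ring closure, G ⇌ E”.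

The flask gave all of G has reacted and 40.2%.

    G + J → D (k = 0.00530 M⁻¹ min⁻¹)
    J → L (k = 6.30 × 10⁻⁴ min⁻¹)
    E ⇌ Q (K = 0.720, k = 0.0100 min⁻¹)
    G → E (k = 0.00300 min⁻¹)
    2 G → J (k = 5.40 × 10⁻⁴ M⁻¹ min⁻¹)

The back step joins E with Q, and G → E has none. G, the limiting reagent, stood at 1.75% of its charge at 0.750 d, which is 7.14 half-lives, and at 0% at 15.0 d. The flask had come to rest: left until 150 d, it still showed E at 40.2%, with no change.

Read at 4.0 d, the same flask was 38.1 half-lives along, so I expected the level again. It showed E at 40.2% and G at 0%.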